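The route rests on cutting the C2=C3 enone alkene and the C8–C9 bond (as its alkene) of the tricycle, which leaves the all-trans cyclobutane C4–C5–C11–C10. One ruthenium-catalysed double ring-closing metathesis then stitches both bridging rings onto it: the six-membered enone ring across the cis-1,3 pair C4/C11 on one face and the seven-membered ring across the cis-1,3 pair C5/C10 on the other. The precursor is a monocyclic tetraene: C4 isopropenyl, C11 acryloyl, C10 methyl/vinyl and the C5 side chain CMe2–CH(OTBS)–CH=CH2, with C7 already set. Cyclopentenone chemistry and a Wolff ring contraction supply it; dihydroxylation and two acylations finish.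

Key step: step 16

Numbering: cyclobutane and tricyclic compounds carry the target's locants (C1 ketone carbon; C2=C3 enone alkene; C4, C5, C11, C10 cyclobutane; C6 CMe2; C7–C9 oxygenated carbons); cyclopentane intermediates carry their IUPAC locants.
Assumption: in diol 38 the C9 hydroxyl, neopentylic to the quaternary C10, is the less reactive one toward acylation, so the angelate is placed first at C8.

Step 1
Reactants: 1 (4R)-4-[(tert-butyldimethylsilyl)oxy]cyclopent-2-en-1-one; 2 iodine
Product: 3 (4R)-4-[(tert-butyldimethylsilyl)oxy]-2-iodocyclopent-2-en-1-one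
Conditions: iodine (1.6 equiv), pyridine/CH2Cl2 1:1, 0 °C → rt
Reagents that add atoms: iodine (2), II
Why: α-Iodination of an enone by pyridine addition, iodination of the enolate and elimination (Baylis–Hillman-type sequence), routine for 4-silyloxycyclopentenones and without effect on the C4 stereocentre.

Step 2
Reactants: 3 (4R)-4-[(tert-butyldimethylsilyl)oxy]-2-iodocyclopent-2-en-1-one; 4 methylzinc chloride
Product: 5 (4R)-4-[(tert-butyldimethylsilyl)oxy]-2-methylcyclopent-2-en-1-one
Conditions: CH3ZnCl (1.5 equiv), PdCl2(dppf) (5 mol%), THF, 0 °C → rt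
Reagents that add atoms: methylzinc chloride (4), C[Zn]Cl
Why: Negishi cross-coupling at the carbon–iodine bond of an α-iodo enone; the alkylzinc reagent neither adds to the enone nor is basic enough to eliminate the silyloxy group.

Step 3
Reactants: 5 (4R)-4-[(tert-butyldimethylsilyl)oxy]-2-methylcyclopent-2-en-1-one; 6 isopropenylmagnesium bromide; 7 formaldehyde
Product: 9 (2S,3R,4R)-4-[(tert-butyldimethylsilyl)oxy]-2-(hydroxymethyl)-2-methyl-3-(prop-1-en-2-yl)cyclopentan-1-one, via bromomagnesium enolate 8 (not isolated)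
Conditions: CH2=C(CH3)MgBr (1.5 equiv), CuBr·SMe2 (20 mol%), THF, −78 → −40 °C; then CH2O (gas, cracked from paraformaldehyde), −78 °C; aq. NH4Cl
Reagents that add atoms: isopropenylmagnesium bromide (6), C=C(C)[Mg]Br; formaldehyde (7), C=O
Why: Copper-catalysed conjugate addition of a Grignard reagent with aldol capture of the enolate (three-component coupling): isopropenyl should add to C3 anti to the C4 silyloxy group, and formaldehyde should then enter C2 of the tetrasubstituted enolate anti to the new C3 substituent, which sets the quaternary centre with methyl cis and CH2OH trans to isopropenyl.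

Step 4
Reactants: 9 (2S,3R,4R)-4-[(tert-butyldimethylsilyl)oxy]-2-(hydroxymethyl)-2-methyl-3-(prop-1-en-2-yl)cyclopentan-1-one
Product: 10 (1S,2R,3R)-3-[(tert-butyldimethylsilyl)oxy]-1-methyl-5-oxo-2-(prop-1-en-2-yl)cyclopentane-1-carbaldehyde
Conditions: Dess–Martin periodinane (1.3 equiv), CH2Cl2, 0 °C → rt
Reagents that add atoms: none
Why: Dess–Martin oxidation of the primary alcohol to a non-enolisable aldehyde under neutral conditions that avoid retro-aldol loss of formaldehyde; no stereocentre is touched.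

Step 5
Reactants: 10 (1S,2R,3R)-3-[(tert-butyldimethylsilyl)oxy]-1-methyl-5-oxo-2-(prop-1-en-2-yl)cyclopentane-1-carbaldehyde; 11 methyltriphenylphosphonium bromide
Product: 12 (2R,3R,4R)-4-[(tert-butyldimethylsilyl)oxy]-2-ethenyl-2-methyl-3-(prop-1-en-2-yl)cyclopentan-1-one
Conditions: Ph3PCH3Br (1.2 equiv), KN(SiMe3)2 (1.1 equiv), THF, 0 °C; then 10, −78 → 0 °C
Reagents that add atoms: methyltriphenylphosphonium bromide (11), C[P+](c1ccccc1)(c1ccccc1)c1ccccc1.[Br-]
Why: Wittig methylenation, chemoselective at low temperature for the aldehyde over the cyclopentanone that is flanked by the quaternary carbon, which itself cannot epimerise.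

Step 6
Reactants: 12 (2R,3R,4R)-4-[(tert-butyldimethylsilyl)oxy]-2-ethenyl-2-methyl-3-(prop-1-en-2-yl)cyclopentan-1-one
Product: 13 (4R,5R)-5-ethenyl-5-methyl-4-(prop-1-en-2-yl)cyclopent-2-en-1-one
Conditions: DBU (1.1 equiv), CH2Cl2, −20 → 0 °C, short contact time
Reagents that add atoms: none
Why: E1cB β-elimination of silanol from a β-silyloxy ketone, the classical entry to 4-substituted cyclopent-2-enones, which removes the now redundant carbinol centre and places the enone on the unsubstituted side; brief exposure at low temperature should avoid γ-deprotonation at C4.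

Step 7
Reactants: 13 (4R,5R)-5-ethenyl-5-methyl-4-(prop-1-en-2-yl)cyclopent-2-en-1-one; 14 1-methoxy-2-methyl-1-(trimethylsilyloxy)prop-1-ene
Product: 16 methyl 2-[(1R,2R,3R)-3-ethenyl-3-methyl-4-oxo-2-(prop-1-en-2-yl)cyclopentyl]-2-methylpropanoate, via silyl enol ether 15 (not isolated)
Conditions: 14 (2 equiv), HN(SO2CF3)2 (2 mol%, gives Me3SiN(SO2CF3)2 in situ), CH2Cl2, −78 → −40 °C; then 1 M HCl, THF, 0 °C
Reagents that add atoms: 1-methoxy-2-methyl-1-(trimethylsilyloxy)prop-1-ene (14), COC(O[Si](C)(C)C)=C(C)C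
Why: Mukaiyama–Michael addition of a silyl ketene acetal under silylium catalysis, in which the nucleophile should enter the β-carbon anti to the adjacent isopropenyl group (trans relationship of side chain and isopropenyl) before acid hydrolyses the silyl enol ether.

Step 8
Reactants: 16 methyl 2-[(1R,2R,3R)-3-ethenyl-3-methyl-4-oxo-2-(prop-1-en-2-yl)cyclopentyl]-2-methylpropanoate
Product: 17 2-[(1R,2R,3R)-3-ethenyl-4-hydroxy-3-methyl-2-(prop-1-en-2-yl)cyclopentyl]-2-methylpropan-1-ol (both C4 epimers)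
Conditions: LiAlH4 (2 equiv), Et2O, 0 °C → rt; aqueous NaOH work-up
Reagents that add atoms: none
Why: Hydride reduction of ketone and ester together, a deliberate over-reduction that removes any need to tell the two carbonyl groups apart; the alkenes are inert and the ring carbinol configuration is irrelevant because step 9 erases it.

Step 9
Reactants: 17 2-[(1R,2R,3R)-3-ethenyl-4-hydroxy-3-methyl-2-(prop-1-en-2-yl)cyclopentyl]-2-methylpropan-1-ol
Product: 18 2-[(1R,2R,3R)-3-ethenyl-3-methyl-4-oxo-2-(prop-1-en-2-yl)cyclopentyl]-2-methylpropanal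
Conditions: (COCl)2, DMSO, CH2Cl2, −78 °C; Et3N, −78 °C → rt
Reagents that add atoms: none
Why: Swern oxidation, in which both hydroxyls are activated as alkoxysulfonium salts before base is added, so that no lactol can form and be over-oxidised to a lactone; the α-quaternary aldehyde cannot enolise.

Step 10
Reactants: 18 2-[(1R,2R,3R)-3-ethenyl-3-methyl-4-oxo-2-(prop-1-en-2-yl)cyclopentyl]-2-methylpropanal; 19 vinylmagnesium bromide
Product: 20 (2R,3R,4R)-2-ethenyl-4-[(3R)-3-hydroxy-2-methylpent-4-en-2-yl]-2-methyl-3-(prop-1-en-2-yl)cyclopentan-1-one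
Conditions: Zn(CH=CH2)2 [from CH2=CHMgBr (4 equiv) and ZnCl2 (2 equiv), THF; magnesium salts precipitated with 1,4-dioxane], (+)-MIB [(2R)-3-exo-morpholinoisoborneol, 10 mol%], toluene, −20 → 0 °C; aq. NH4Cl
Reagents that add atoms: vinylmagnesium bromide (19), C=C[Mg]Br
Why: Amino-alcohol-catalysed enantioselective alkenylzinc addition to an aldehyde, which leaves the hindered ketone alone; the ligand enantiomer is chosen to deliver the vinyl group to the Re face (the antipode delivers to the Si face in dialkylzinc additions), setting C7 as R under catalyst control because the ring stereocentres are too remote to interfere.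

Step 11
Reactants: 20 (2R,3R,4R)-2-ethenyl-4-[(3R)-3-hydroxy-2-methylpent-4-en-2-yl]-2-methyl-3-(prop-1-en-2-yl)cyclopentan-1-one; 21 tert-butyldimethylsilyl trifluoromethanesulfonate
Product: 22 (2R,3R,4R)-4-{(3R)-3-[(tert-butyldimethylsilyl)oxy]-2-methylpent-4-en-2-yl}-2-ethenyl-2-methyl-3-(prop-1-en-2-yl)cyclopentan-1-one
Conditions: TBSOTf (1.5 equiv), 2,6-lutidine (3 equiv), CH2Cl2, −78 → 0 °C; dilute acid wash
Reagents that add atoms: tert-butyldimethylsilyl trifluoromethanesulfonate (21), CC(C)(C)[Si](C)(C)OS(=O)(=O)C(F)(F)F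
Why: Silylation of a hindered secondary alcohol with a silyl triflate; any silyl enol ether formed at the ketone is cleaved again in the acidic wash.

Step 12
Reactants: 22 (2R,3R,4R)-4-{(3R)-3-[(tert-butyldimethylsilyl)oxy]-2-methylpent-4-en-2-yl}-2-ethenyl-2-methyl-3-(prop-1-en-2-yl)cyclopentan-1-one; 23 2,2,2-trifluoroethyl trifluoroacetate; 24 4-acetamidobenzenesulfonyl azide
Product: 26 (2R,3R,4R)-4-{(3R)-3-[(tert-butyldimethylsilyl)oxy]-2-methylpent-4-en-2-yl}-5-diazo-2-ethenyl-2-methyl-3-(prop-1-en-2-yl)cyclopentan-1-one, via trifluoroacetyl ketone 25 (not isolated)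
Conditions: LiN(SiMe3)2, THF, −78 °C; CF3CO2CH2CF3, −78 °C; 1 M HCl work-up; then 4-acetamidobenzenesulfonyl azide, Et3N, H2O (1 equiv), MeCN, rt
Reagents that add atoms: 4-acetamidobenzenesulfonyl azide (24), CC(=O)Nc1ccc(cc1)S(=O)(=O)N=[N+]=[N-]; 2,2,2-trifluoroethyl trifluoroacetate (23), O=C(OCC(F)(F)F)C(F)(F)F (its atoms stay only in 25)
Why: Deacylative diazo transfer (Claisen trifluoroacetylation followed by sulfonyl azide), regiochemically unambiguous because C5 is the only α-carbon that carries hydrogen.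

Step 13
Reactants: 26 (2R,3R,4R)-4-{(3R)-3-[(tert-butyldimethylsilyl)oxy]-2-methylpent-4-en-2-yl}-5-diazo-2-ethenyl-2-methyl-3-(prop-1-en-2-yl)cyclopentan-1-one; 27 methanol
Product: 30 methyl (1R,2R,3R,4S)-4-{(3R)-3-[(tert-butyldimethylsilyl)oxy]-2-methylpent-4-en-2-yl}-2-ethenyl-2-methyl-3-(prop-1-en-2-yl)cyclobutane-1-carboxylate, via ketene 28 (not isolated), via C11-epimeric methyl ester 29 (not isolated)
Conditions: hν (medium-pressure Hg lamp, Pyrex, λ > 300 nm), MeOH, 0 °C; then NaOMe (0.3 equiv), MeOH, 25–45 °C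
Reagents that add atoms: methanol (27), CO
Why: Photochemical Wolff rearrangement of a cyclic α-diazo ketone (ring contraction) with 1,2-shift of the quaternary carbon under retention and capture of the ketene by methanol, followed by base equilibration of the ester α-centre C11 to the epimer trans to both the bulky C5 side chain and the C10 vinyl group, which should give the all-trans cyclobutane.

Step 14
Reactants: 30 methyl (1R,2R,3R,4S)-4-{(3R)-3-[(tert-butyldimethylsilyl)oxy]-2-methylpent-4-en-2-yl}-2-ethenyl-2-methyl-3-(prop-1-en-2-yl)cyclobutane-1-carboxylate; 31 N,O-dimethylhydroxylamine hydrochloride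
Product: 32 (1R,2R,3R,4S)-4-{(3R)-3-[(tert-butyldimethylsilyl)oxy]-2-methylpent-4-en-2-yl}-2-ethenyl-N-methoxy-N,2-dimethyl-3-(prop-1-en-2-yl)cyclobutane-1-carboxamide
Conditions: MeNHOMe·HCl (3 equiv), iPrMgCl (6 equiv), THF, −20 → 0 °C
Reagents that add atoms: N,O-dimethylhydroxylamine hydrochloride (31), CNOC.Cl
Why: Aminolysis of a methyl ester by the magnesium amide of N,O-dimethylhydroxylamine (Weinreb amide formation), harmless to C11 because that centre already has its thermodynamic configuration.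

Step 15
Reactants: 32 (1R,2R,3R,4S)-4-{(3R)-3-[(tert-butyldimethylsilyl)oxy]-2-methylpent-4-en-2-yl}-2-ethenyl-N-methoxy-N,2-dimethyl-3-(prop-1-en-2-yl)cyclobutane-1-carboxamide; 19 vinylmagnesium bromide
Product: 33 1-[(1R,2R,3R,4S)-4-{(3R)-3-[(tert-butyldimethylsilyl)oxy]-2-methylpent-4-en-2-yl}-2-ethenyl-2-methyl-3-(prop-1-en-2-yl)cyclobutyl]prop-2-en-1-one (all-trans tetraene)
Conditions: CH2=CHMgBr (3 equiv), THF, 0 °C; inverse quench into cold 1 M HCl
Reagents that add atoms: vinylmagnesium bromide (19), C=C[Mg]Br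
Why: Weinreb ketone synthesis, in which the chelated tetrahedral adduct prevents over-addition and the inverse acidic quench keeps the liberated amine from adding to the new vinyl ketone.

Step 16
Reactants: 33 1-[(1R,2R,3R,4S)-4-{(3R)-3-[(tert-butyldimethylsilyl)oxy]-2-methylpent-4-en-2-yl}-2-ethenyl-2-methyl-3-(prop-1-en-2-yl)cyclobutyl]prop-2-en-1-one
Product: 35 tricyclic dienone (4R,5S,7R,10R,11R; C1 ketone; C2=C3 and C8=C9 alkenes; C7 tert-butyldimethylsilyl ether), via bicyclic vinyl ketone 34 (not isolated)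
Conditions: (H2IMes)(PCy3)Cl2Ru=CHPh (second-generation Grubbs catalyst, 10 mol% in two portions), 1,4-benzoquinone (10 mol%), toluene (2 mM), 80 °C, argon sparge
Reagents that add atoms: none
Why: Olefin metathesis by the metallacyclobutane mechanism: the ruthenium benzylidene is exchanged onto a monosubstituted vinyl group, and each ring forms by intramolecular (2+2) cycloaddition to a ruthenacyclobutane and cycloreversion, with ethene expelled. The closest known reaction type is tandem ring-closing metathesis of tetraenes, including enone-forming closure of a vinyl ketone onto a 1,1-disubstituted alkene with this catalyst. The seven-membered ring closes across C5 and C10 (new C8=C9 cis-alkene, bicyclo[4.1.1]octene 34), and the six-membered ring closes across C11 and C4 (new C2=C3 trisubstituted enone, bicyclo[3.1.1]heptenone). No stereocentre is created; C4, C5, C7, C10 and C11 are carried through unchanged. The selectivity needed is the pairing of the arms: the all-trans cyclobutane holds the C4/C11 arms on one face and the C5/C10 arms on the other, so both cis-1,3 pairs can be pseudo-axial at once in the puckered ring, whereas the trans-1,2 pairings would give trans-fused bicycles (C10/C11 and C10/C4 cannot close, C5/C4 and C5/C11 only with strain), and the electron-poor acryloyl group, the slowest partner, should be engaged last, after the first bridge has locked the pucker. High dilution, removal of ethene and 80 °C serve the slow enone-forming closure, and benzoquinone suppresses alkene isomerisation by ruthenium hydrides.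

Step 17
Reactants: 35 tricyclic dienone (C7 tert-butyldimethylsilyl ether); 36 4-methylmorpholine N-oxide; 37 water
Product: 38 tricyclic C8,C9-cis-diol (4R,5S,7S,8S,9S,10R,11R; C7 tert-butyldimethylsilyl ether; C2=C3 enone intact)
Conditions: OsO4 (5 mol%), NMO (2 equiv), acetone/H2O 10:1, 0 °C → rt
Reagents that add atoms: 4-methylmorpholine N-oxide (36), C[N+]1([O-])CCOCC1; water (37), O
Why: Catalytic OsO4/NMO syn-dihydroxylation of the isolated cis-alkene in preference to the electron-poor trisubstituted enone; the two faces of C8=C9 differ essentially only in the allylic C7 silyloxy group, so OsO4 should approach anti to it and set C8 and C9 together, cis to each other and trans to O7.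

Step 18
Reactants: 38 tricyclic C8,C9-cis-diol (C7 tert-butyldimethylsilyl ether); 39 angelic acid [(Z)-2-methylbut-2-enoic acid]
Product: 40 C8 mono-angelate (4R,5S,7S,8S,9S,10R,11R; C9 hydroxyl free; C7 tert-butyldimethylsilyl ether)
Conditions: angelic acid (1.5 equiv), 2,4,6-Cl3C6H2COCl (1.5 equiv), Et3N (3 equiv), toluene, rt; then 38, 80 °C
Reagents that add atoms: angelic acid (39), C/C=C(/C)C(=O)O
Why: Yamaguchi esterification through the mixed 2,4,6-trichlorobenzoic anhydride without a nucleophilic catalyst, the conditions that transfer an angeloyl group without Z-to-E isomerisation; the C8 hydroxyl should react ahead of the neopentylic C9 hydroxyl next to the quaternary C10.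

Step 19
Reactants: 40 C8 mono-angelate (C9 hydroxyl free); 41 isovaleric anhydride (3-methylbutanoic anhydride)
Product: 42 C8 angelate C9 isovalerate (4R,5S,7S,8S,9S,10R,11R; C7 tert-butyldimethylsilyl ether)
Conditions: isovaleric anhydride (3 equiv), DMAP (0.2 equiv), Et3N (4 equiv), CH2Cl2, 0 °C → rt
Reagents that add atoms: isovaleric anhydride (41), CC(C)CC(=O)OC(=O)CC(C)C
Why: DMAP-catalysed acylation with an unhindered aliphatic anhydride, forceful enough for the neopentylic C9 hydroxyl, the only free hydroxyl left, and run cold to hold back migration of the conjugated, sluggish angelate.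

Step 20
Reactants: 42 C8 angelate C9 isovalerate (C7 tert-butyldimethylsilyl ether)
Product: 43 CNP0151972.1 (4R,5S,7S,8R,9S,10R,11R; C7 hydroxyl free; C8 angelate; C9 isovalerate)
Conditions: HF·pyridine, pyridine/THF, 0 °C → rt
Reagents that add atoms: none
Why: Desilylation with buffered, non-basic fluoride, so that no alkoxide forms at C7 that could take over the neighbouring C8 ester, and the angelate and the enone stay untouched.

Compound list
1 | (4R)-4-[(tert-butyldimethylsilyl)oxy]cyclopent-2-en-1-one | O=C1C=C[C@H](O[Si](C)(C)C(C)(C)C)C1 | starting material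
2 | iodine | II | starting material
3 | (4R)-4-[(tert-butyldimethylsilyl)oxy]-2-iodocyclopent-2-en-1-one | O=C1C(I)=C[C@H](O[Si](C)(C)C(C)(C)C)C1 | intermediate
4 | methylzinc chloride | C[Zn]Cl | starting material
5 | (4R)-4-[(tert-butyldimethylsilyl)oxy]-2-methylcyclopent-2-en-1-one | O=C1C(C)=C[C@H](O[Si](C)(C)C(C)(C)C)C1 | intermediate
6 | isopropenylmagnesium bromide | C=C(C)[Mg]Br | starting material
7 | formaldehyde (monomer from paraformaldehyde) | C=O | starting material
8 | bromomagnesium (3R,4R)-4-[(tert-butyldimethylsilyl)oxy]-2-methyl-3-(prop-1-en-2-yl)cyclopent-1-en-1-olate | Br[Mg]OC1=C(C)[C@@H](C(C)=C)[C@H](O[Si](C)(C)C(C)(C)C)C1 | intermediate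
9 | (2S,3R,4R)-4-[(tert-butyldimethylsilyl)oxy]-2-(hydroxymethyl)-2-methyl-3-(prop-1-en-2-yl)cyclopentan-1-one | O=C1[C@](C)(CO)[C@@H](C(C)=C)[C@H](O[Si](C)(C)C(C)(C)C)C1 | intermediate
10 | (1S,2R,3R)-3-[(tert-butyldimethylsilyl)oxy]-1-methyl-5-oxo-2-(prop-1-en-2-yl)cyclopentane-1-carbaldehyde | O=C1[C@](C)(C=O)[C@@H](C(C)=C)[C@H](O[Si](C)(C)C(C)(C)C)C1 | intermediate
11 | methyltriphenylphosphonium bromide | C[P+](c1ccccc1)(c1ccccc1)c1ccccc1.[Br-] | starting material
12 | (2R,3R,4R)-4-[(tert-butyldimethylsilyl)oxy]-2-ethenyl-2-methyl-3-(prop-1-en-2-yl)cyclopentan-1-one | O=C1[C@](C)(C=C)[C@@H](C(C)=C)[C@H](O[Si](C)(C)C(C)(C)C)C1 | intermediate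
13 | (4R,5R)-5-ethenyl-5-methyl-4-(prop-1-en-2-yl)cyclopent-2-en-1-one | O=C1[C@](C)(C=C)[C@@H](C(C)=C)C=C1 | intermediate
14 | 1-methoxy-2-methyl-1-(trimethylsilyloxy)prop-1-ene | COC(O[Si](C)(C)C)=C(C)C | starting material
15 | methyl 2-[(1S,4R,5R)-4-ethenyl-4-methyl-5-(prop-1-en-2-yl)-3-(trimethylsilyloxy)cyclopent-2-en-1-yl]-2-methylpropanoate | C1=C(O[Si](C)(C)C)[C@](C)(C=C)[C@@H](C(C)=C)[C@@H]1C(C)(C)C(=O)OC | intermediate
16 | methyl 2-[(1R,2R,3R)-3-ethenyl-3-methyl-4-oxo-2-(prop-1-en-2-yl)cyclopentyl]-2-methylpropanoate | O=C1[C@](C)(C=C)[C@@H](C(C)=C)[C@H](C(C)(C)C(=O)OC)C1 | intermediate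
17 | 2-[(1R,2R,3R)-3-ethenyl-4-hydroxy-3-methyl-2-(prop-1-en-2-yl)cyclopentyl]-2-methylpropan-1-ol (C4 epimers) | OC1[C@](C)(C=C)[C@@H](C(C)=C)[C@H](C(C)(C)CO)C1 | intermediate
18 | 2-[(1R,2R,3R)-3-ethenyl-3-methyl-4-oxo-2-(prop-1-en-2-yl)cyclopentyl]-2-methylpropanal | O=C1[C@](C)(C=C)[C@@H](C(C)=C)[C@H](C(C)(C)C=O)C1 | intermediate
19 | vinylmagnesium bromide | C=C[Mg]Br | starting material
20 | (2R,3R,4R)-2-ethenyl-4-[(3R)-3-hydroxy-2-methylpent-4-en-2-yl]-2-methyl-3-(prop-1-en-2-yl)cyclopentan-1-one | O=C1[C@](C)(C=C)[C@@H](C(C)=C)[C@H](C(C)(C)[C@H](O)C=C)C1 | intermediate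
21 | tert-butyldimethylsilyl trifluoromethanesulfonate | CC(C)(C)[Si](C)(C)OS(=O)(=O)C(F)(F)F | starting material
22 | (2R,3R,4R)-4-{(3R)-3-[(tert-butyldimethylsilyl)oxy]-2-methylpent-4-en-2-yl}-2-ethenyl-2-methyl-3-(prop-1-en-2-yl)cyclopentan-1-one | O=C1[C@](C)(C=C)[C@@H](C(C)=C)[C@H](C(C)(C)[C@H](O[Si](C)(C)C(C)(C)C)C=C)C1 | intermediate
23 | 2,2,2-trifluoroethyl trifluoroacetate | O=C(OCC(F)(F)F)C(F)(F)F | starting material
24 | 4-acetamidobenzenesulfonyl azide | CC(=O)Nc1ccc(cc1)S(=O)(=O)N=[N+]=[N-] | starting material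
25 | 5-(trifluoroacetyl) derivative of 22 (C5 epimers, largely enolised) | O=C1[C@](C)(C=C)[C@@H](C(C)=C)[C@H](C(C)(C)[C@H](O[Si](C)(C)C(C)(C)C)C=C)C1C(=O)C(F)(F)F | intermediate
26 | (2R,3R,4R)-4-{(3R)-3-[(tert-butyldimethylsilyl)oxy]-2-methylpent-4-en-2-yl}-5-diazo-2-ethenyl-2-methyl-3-(prop-1-en-2-yl)cyclopentan-1-one | O=C1[C@](C)(C=C)[C@@H](C(C)=C)[C@H](C(C)(C)[C@H](O[Si](C)(C)C(C)(C)C)C=C)C1=[N+]=[N-] | intermediate
27 | methanol | CO | starting material
28 | {(2R,3R,4R)-4-{(3R)-3-[(tert-butyldimethylsilyl)oxy]-2-methylpent-4-en-2-yl}-2-ethenyl-2-methyl-3-(prop-1-en-2-yl)cyclobutylidene}methanone (ketene) | C=C[C@@H](O[Si](C)(C)C(C)(C)C)C(C)(C)[C@@H]1C(=C=O)[C@](C)(C=C)[C@H]1C(C)=C | intermediate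
29 | methyl (1S,2R,3R,4S)-4-{(3R)-3-[(tert-butyldimethylsilyl)oxy]-2-methylpent-4-en-2-yl}-2-ethenyl-2-methyl-3-(prop-1-en-2-yl)cyclobutane-1-carboxylate (C11 epimer of 30) | C=C[C@@H](O[Si](C)(C)C(C)(C)C)C(C)(C)[C@@H]1[C@H](C(=O)OC)[C@](C)(C=C)[C@H]1C(C)=C | intermediate
30 | methyl (1R,2R,3R,4S)-4-{(3R)-3-[(tert-butyldimethylsilyl)oxy]-2-methylpent-4-en-2-yl}-2-ethenyl-2-methyl-3-(prop-1-en-2-yl)cyclobutane-1-carboxylate | C=C[C@@H](O[Si](C)(C)C(C)(C)C)C(C)(C)[C@@H]1[C@@H](C(=O)OC)[C@](C)(C=C)[C@H]1C(C)=C | intermediate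
31 | N,O-dimethylhydroxylamine hydrochloride | CNOC.Cl | starting material
32 | (1R,2R,3R,4S)-4-{(3R)-3-[(tert-butyldimethylsilyl)oxy]-2-methylpent-4-en-2-yl}-2-ethenyl-N-methoxy-N,2-dimethyl-3-(prop-1-en-2-yl)cyclobutane-1-carboxamide | C=C[C@@H](O[Si](C)(C)C(C)(C)C)C(C)(C)[C@@H]1[C@@H](C(=O)N(C)OC)[C@](C)(C=C)[C@H]1C(C)=C | intermediate
33 | 1-[(1R,2R,3R,4S)-4-{(3R)-3-[(tert-butyldimethylsilyl)oxy]-2-methylpent-4-en-2-yl}-2-ethenyl-2-methyl-3-(prop-1-en-2-yl)cyclobutyl]prop-2-en-1-one (all-trans tetraene) | C=C[C@@H](O[Si](C)(C)C(C)(C)C)C(C)(C)[C@@H]1[C@@H](C(=O)C=C)[C@](C)(C=C)[C@H]1C(C)=C | intermediate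
34 | bicyclic vinyl ketone: seven-membered ring closed across C5/C10 (C8=C9), C11 acryloyl and C4 isopropenyl still open, C7 tert-butyldimethylsilyl ether (4R,5S,7R,10R,11R) | C1[C@@H](O[Si](C)(C)C(C)(C)C)C(C)(C)[C@@H]2[C@@H](C(=O)C=C)[C@](C)(C=1)[C@H]2C(C)=C | intermediate
35 | tricyclic dienone: C1 ketone, C2=C3 and C8=C9 alkenes, 3,6,6,10-tetramethyl, C7 tert-butyldimethylsilyl ether (4R,5S,7R,10R,11R) | C1[C@@H](O[Si](C)(C)C(C)(C)C)C(C)(C)[C@@H]2[C@H]3C(=O)C=C(C)[C@@H]2[C@@]3(C)C=1 | intermediate
36 | 4-methylmorpholine N-oxide | C[N+]1([O-])CCOCC1 | starting material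
37 | water | O | starting material
38 | tricyclic C8,C9-cis-diol, C7 tert-butyldimethylsilyl ether, C2=C3 enone (4R,5S,7S,8S,9S,10R,11R) | O[C@@H]1[C@@H](O[Si](C)(C)C(C)(C)C)C(C)(C)[C@@H]2[C@H]3C(=O)C=C(C)[C@@H]2[C@@]3(C)[C@@H]1O | intermediate
39 | angelic acid, (Z)-2-methylbut-2-enoic acid | C/C=C(/C)C(=O)O | starting material
40 | C8 mono-angelate of 38, C9 hydroxyl free (4R,5S,7S,8S,9S,10R,11R) | C/C=C(/C)C(=O)O[C@@H]1[C@@H](O[Si](C)(C)C(C)(C)C)C(C)(C)[C@@H]2[C@H]3C(=O)C=C(C)[C@@H]2[C@@]3(C)[C@@H]1O | intermediate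
41 | isovaleric anhydride (3-methylbutanoic anhydride) | CC(C)CC(=O)OC(=O)CC(C)C | starting material
42 | C8 angelate C9 isovalerate, C7 tert-butyldimethylsilyl ether (4R,5S,7S,8S,9S,10R,11R) | C/C=C(/C)C(=O)O[C@@H]1[C@@H](O[Si](C)(C)C(C)(C)C)C(C)(C)[C@@H]2[C@H]3C(=O)C=C(C)[C@@H]2[C@@]3(C)[C@@H]1OC(=O)CC(C)C | intermediate
43 | CNP0151972.1: C7 hydroxyl, C8 angelate, C9 isovalerate, C1 ketone, C2=C3 (4R,5S,7S,8R,9S,10R,11R) | C/C=C(/C)C(=O)O[C@@H]1[C@@H](O)C(C)(C)[C@@H]2[C@H]3C(=O)C=C(C)[C@@H]2[C@@]3(C)[C@@H]1OC(=O)CC(C)C | target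

Total step count: 20. Longest linear sequence: 20 steps (1 → 43); every other reactant is purchased.

Steps most likely to fail

Step 16. The four alkenes may pair wrongly: the C5 side chain could close onto the acryloyl group as a trans-fused cycloheptenone, the vinyl ketone could oligomerise, or the cascade could stall after the first closure. The fallback separates the two closures so that the acryloyl group is absent while the first ring forms. It sets out from Weinreb amide 32: the second-generation Grubbs catalyst in dilute toluene closes only the seven-membered ring to the bicyclic Weinreb amide F1. Vinylmagnesium bromide then converts F1 into the bicyclic vinyl ketone 34, now isolated. A second ring-closing metathesis with the second-generation Hoveyda–Grubbs catalyst (H2IMes)Cl2Ru=CH(C6H4-2-OiPr) at 80–110 °C closes the enone ring and comes back to the route at 35.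

Step 18. The acylation may not discriminate between the C8 and C9 hydroxyls, may go on to the diester, or the angeloyl group may isomerise at the temperature needed; the first ester may also migrate across the cis-diol in step 19. The fallback makes the angeloylation the last acylation, on a single free hydroxyl, and uses silylation (more sensitive to hindrance than acylation and free of migration) to mark C8. It sets out from diol 38: triethylsilyl chloride and imidazole in DMF at −20 °C give the C8 triethylsilyl ether F2. Isovaleric anhydride with DMAP then acylates C9 to the silyl ether isovalerate F3. PPTS in methanol at 0 °C removes only the triethylsilyl group to give the C8 alcohol F4. Yamaguchi angeloylation of F4 as in step 18 comes back to the route at 42.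

Step 7. Carbon–carbon bond formation at the congested β-carbon may fail through proton transfer, 1,2-attack or simple lack of reaction of the tertiary nucleophile. The fallback uses a slimmer tertiary carbanion and reaches the aldehyde oxidation level directly. It sets out from enone 13: lithiated isobutyronitrile (LiN(iPr)2, THF/DMPU, −78 → −20 °C) adds in the conjugate sense anti to the isopropenyl group, and Me3SiCl traps the enolate as the silyl enol ether nitrile F5. Reduction with iBu2AlH in toluene at −78 °C and aqueous HCl work-up hydrolyse the aluminium imine and the enol ether together. This comes back to the route at keto aldehyde 18 and bypasses 16 and 17.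

Further compounds
F1 | step 16 | bicyclic Weinreb amide: seven-membered ring closed across C5/C10 (C8=C9), C11 N-methoxy-N-methylcarboxamide, C4 isopropenyl, C7 tert-butyldimethylsilyl ether (4R,5S,7R,10R,11R) | C1[C@@H](O[Si](C)(C)C(C)(C)C)C(C)(C)[C@@H]2[C@@H](C(=O)N(C)OC)[C@](C)(C=1)[C@H]2C(C)=C
F2 | step 18 | C8 triethylsilyl ether of diol 38 (C9 hydroxyl free) | CC[Si](CC)(CC)O[C@@H]1[C@@H](O[Si](C)(C)C(C)(C)C)C(C)(C)[C@@H]2[C@H]3C(=O)C=C(C)[C@@H]2[C@@]3(C)[C@@H]1O
F3 | step 18 | C8 triethylsilyl ether C9 isovalerate | CC[Si](CC)(CC)O[C@@H]1[C@@H](O[Si](C)(C)C(C)(C)C)C(C)(C)[C@@H]2[C@H]3C(=O)C=C(C)[C@@H]2[C@@]3(C)[C@@H]1OC(=O)CC(C)C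
F4 | step 18 | C9 isovalerate with free C8 hydroxyl (C7 tert-butyldimethylsilyl ether) | O[C@@H]1[C@@H](O[Si](C)(C)C(C)(C)C)C(C)(C)[C@@H]2[C@H]3C(=O)C=C(C)[C@@H]2[C@@]3(C)[C@@H]1OC(=O)CC(C)C
F5 | step 7 | 2-[(1S,4R,5R)-4-ethenyl-4-methyl-5-(prop-1-en-2-yl)-3-(trimethylsilyloxy)cyclopent-2-en-1-yl]-2-methylpropanenitrile | C1=C(O[Si](C)(C)C)[C@](C)(C=C)[C@@H](C(C)=C)[C@@H]1C(C)(C)C#N
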